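**Retrosynthetic overview**

1. The target is a (3S)-isoflavanone. The last step removes three aryl silyl ethers. C3 is set just before that by palladium-catalysed decarboxylative protonation of the allyl enol carbonate of the racemic ketone, because a base-mediated ring closure would give the racemate and C3 stays enolisable.
2. Ring C: C4–C4a comes from intramolecular Friedel–Crafts acylation of a 3-aryloxy-2-arylpropanoic acid. O1–C2 comes from oxa-Michael addition of the symmetric 3,5-bis(silyloxy)-4-prenylphenol (ring A, from phloroglucinol) to the 2-arylacrylate made by α-methylenation of the ring B arylacetate. The symmetry of the phenol fixes the prenyl group at C6.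
3. The strategy rests on ring B and its four contiguous substituents: C1' (carbon), C2' (OMe), C3' (E-alkenyl) and C4' (OH). A vinylketene–alkyne benzannulation of a vinyl diazo ketone with a methoxy enyne writes this pattern in one step and forms C1'–C6', C1'–C2', C3'–C4' and C4'–C5'.
4. Precursors: the diazo ketone from methyl succinyl chloride by Stille acylation and diazo transfer; the enyne from 3-methylbut-1-yne (hydrozirconation–iodination) and methoxyacetylide (Negishi coupling).
5. Order of rings: ring B (step 5), then ring C (step 13) closed onto the preformed ring A.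

Key step: step 5

Remark: in step 15 the ligand antipode is chosen so that it delivers (3S); the sense of protonation depends on the proton source and has to be assigned on the first run.

**Route**

Step 1
Reactants: 1 methyl 4-chloro-4-oxobutanoate; 2 tributyl(vinyl)stannane
Product: 3 methyl 4-oxohex-5-enoate
Conditions: PdCl2(PPh3)2 (2 mol %), BHT (trace), THF, 50 °C
Reagents that add atoms: none
Why: Stille acylation, in which oxidative addition of the acid chloride to zerovalent palladium, vinyl transfer from tin and reductive elimination should give the vinyl ketone without touching the methyl ester.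

Step 2
Reactants: 3 methyl 4-oxohex-5-enoate
Product: 6 methyl 3-diazo-4-oxohex-5-enoate, via lithium dienolate 4 (not isolated), via trifluoroacetyl diketone 5 (not isolated)
Conditions: LiN(SiMe3)2 (1.1 equiv), THF, −78 °C, 3 added slowly; CF3CO2CH2CF3 (1.2 equiv), −78 °C; aqueous HCl work-up; then MsN3 (1.5 equiv), Et3N (1.5 equiv), H2O (1 equiv), MeCN, rt
Reagents that add atoms: methanesulfonyl azide, CS(=O)(=O)N=[N+]=[N-]; 2,2,2-trifluoroethyl trifluoroacetate, O=C(OCC(F)(F)F)C(F)(F)F (its atoms stay in 5 only); LiN(SiMe3)2, C[Si](C)(C)N([Li])[Si](C)(C)C (lithium stays in 4 only)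
Why: Detrifluoroacetylative diazo transfer, in which the only enolisable ketone position (C3) gives the kinetic dienolate, C-trifluoroacetylation activates it, and mesyl azide delivers the diazo group with loss of the trifluoroacetyl group as the sulfonamide; slow addition of 3 to the base at −78 °C keeps enolate and free enone apart.

Step 3
Reactants: 7 3-methylbut-1-yne
Product: 9 (E)-1-iodo-3-methylbut-1-ene, via alkenylzirconocene chloride 8 (not isolated)
Conditions: Cp2Zr(H)Cl (1.1 equiv), CH2Cl2, rt; then I2 (1.0 equiv), 0 °C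
Reagents that add atoms: iodine, II; Cp2Zr(H)Cl, [H][Zr](Cl)(C1C=CC=C1)C1C=CC=C1 (zirconium fragment stays in 8 only)
Why: Hydrozirconation–iodinolysis, in which syn addition of Zr–H places zirconium on the terminal carbon and iodine replaces it with retention, so only the E iodoalkene should form.

Step 4
Reactants: 10 chloroacetaldehyde dimethyl acetal; 9 (E)-1-iodo-3-methylbut-1-ene
Product: 13 (E)-1-methoxy-5-methylhex-3-en-1-yne, via lithium methoxyacetylide 11 (not isolated), via chloro(methoxyethynyl)zinc 12 (not isolated)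
Conditions: LiNEt2 (3.1 equiv), THF, −78 to 0 °C; ZnCl2 (1.5 equiv), 0 °C; 9, Pd(PPh3)4 (3 mol %), THF, rt
Reagents that add atoms: LiNEt2, CCN([Li])CC (lithium stays in 11 only); ZnCl2, Cl[Zn]Cl (zinc and chlorine stay in 12 only)
Why: Negishi coupling, in which double elimination (methanol, then HCl) and deprotonation of the chloroacetal give the methoxyacetylide, transmetalation to zinc moderates it, and zerovalent palladium joins it to the alkenyl iodide with retention of the E geometry.

Step 5
Reactants: 6 methyl 3-diazo-4-oxohex-5-enoate; 13 (E)-1-methoxy-5-methylhex-3-en-1-yne (1.3 equiv)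
Product: 18 methyl 2-[4-hydroxy-2-methoxy-3-[(E)-3-methylbut-1-enyl]phenyl]acetate, via vinylketene 14 (not isolated), via vinylcyclobutenone 15 (not isolated), via dienylketene 16 (not isolated), via cyclohexadienone 17 (not isolated)
Conditions: ClCH2CH2Cl (0.2 M), degassed, hν (365 nm), rt; then 80 °C in the dark
Reagents that add atoms: none
Why: This is the Danheiser benzannulation in its diazo ketone variant: light at 365 nm expels N2 from 6 and the vinyl group shifts to the diazo carbon (photochemical Wolff rearrangement, forming C1'–C6') to give vinylketene 14. Ketene 14 adds to the ynol ether 13 in a (2+2) cycloaddition (forming C3'–C4' and C1'–C2') to give 4-vinylcyclobutenone 15, which opens on warming in a four-electron electrocyclic reaction to dienylketene 16. Ring B is closed by six-electron electrocyclisation of 16 (forming C4'–C5') to cyclohexadienone 17, which tautomerises to the phenol; the closest known reaction type is the vinylketene–alkoxyalkyne aromatic annulation. No stereocentre remains, since the quaternary carbon of racemic 15 becomes aromatic, and the cyclobutenone opening is reversible, so the rotamer with the vinyl group turned inward is drained into ring B. The regiochemistry needed (OMe next to C1', alkenyl next to the new OH) is secured by the polarised ynol ether, whose oxygen-free carbon attacks the ketene carbonyl carbon, and the alkyne of 13 reacts in preference to its alkene because it is the more nucleophilic π bond. Long-wavelength light that neither 13 nor the styrene-type product absorbs should keep the C3' alkene E, and the s-Z conformer of 6 favours concerted Wolff migration over a 1,2-hydride shift from the neighbouring CH2.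

Step 6
Reactants: 18 methyl 2-[4-hydroxy-2-methoxy-3-[(E)-3-methylbut-1-enyl]phenyl]acetate
Product: 19 methyl 2-[2-methoxy-3-[(E)-3-methylbut-1-enyl]-4-(triisopropylsilyloxy)phenyl]acetate
Conditions: TIPSCl (1.3 equiv), imidazole (2.5 equiv), DMF, rt
Reagents that add atoms: chlorotriisopropylsilane, CC(C)[Si](Cl)(C(C)C)C(C)C
Why: Silyl ether formation at the only free hydroxyl (C4') under imidazole catalysis, so that the phenol cannot take part in the base-mediated steps that follow.

Step 7
Reactants: 19 methyl 2-[2-methoxy-3-[(E)-3-methylbut-1-enyl]-4-(triisopropylsilyloxy)phenyl]acetate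
Product: 21 methyl 2-[2-methoxy-3-[(E)-3-methylbut-1-enyl]-4-(triisopropylsilyloxy)phenyl]prop-2-enoate, via hydroxymethyl ester 20 (not isolated)
Conditions: (CH2O)n (3 equiv), K2CO3 (2 equiv), Bu4NI (10 mol %), toluene, 80 °C
Reagents that add atoms: formaldehyde (from paraformaldehyde), C=O
Why: Aldol condensation with formaldehyde, in which the benzylic ester enolate adds to formaldehyde and adduct 20 loses water by E1cB elimination under the same phase-transfer conditions, a standard route to 2-arylacrylates.

Step 8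
Reactants: 22 phloroglucinol (3 equiv); 23 prenyl bromide
Product: 24 2-(3-methylbut-2-enyl)benzene-1,3,5-triol
Conditions: DBU (1 equiv), THF, 0 °C to rt
Reagents that add atoms: none
Why: C-Alkylation of the ambident phloroglucinol anion by the allylic bromide (Friedel–Crafts-type prenylation), with excess phloroglucinol to limit polyprenylation; the symmetric nucleophile needs no regiocontrol.

Step 9
Reactants: 24 2-(3-methylbut-2-enyl)benzene-1,3,5-triol
Product: 25 2-(3-methylbut-2-enyl)-1,3,5-tris(triisopropylsilyloxy)benzene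
Conditions: TIPSOTf (3.5 equiv), 2,6-lutidine (5 equiv), CH2Cl2, 0 °C to rt
Reagents that add atoms: triisopropylsilyl triflate, CC(C)[Si](OS(=O)(=O)C(F)(F)F)(C(C)C)C(C)C
Why: Silyl ether formation with the silyl triflate, which is reactive enough for the two hydroxyls flanked by the prenyl group.

Step 10
Reactants: 25 2-(3-methylbut-2-enyl)-1,3,5-tris(triisopropylsilyloxy)benzene
Product: 26 4-(3-methylbut-2-enyl)-3,5-bis(triisopropylsilyloxy)phenol
Conditions: Bu4NF (1.0 equiv), THF, −78 °C; AcOH quench at −78 °C
Reagents that add atoms: none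
Why: Sterically controlled desilylation, in which fluoride should attack first the silicon para to the prenyl group, whose oxygen has two ortho hydrogens, while the two silyl ethers next to the prenyl CH2 are shielded; one equivalent at low temperature and an acidic quench limit further cleavage.

Step 11
Reactants: 21 methyl 2-[2-methoxy-3-[(E)-3-methylbut-1-enyl]-4-(triisopropylsilyloxy)phenyl]prop-2-enoate (1.2 equiv); 26 4-(3-methylbut-2-enyl)-3,5-bis(triisopropylsilyloxy)phenol
Product: 27 methyl 3-[4-(3-methylbut-2-enyl)-3,5-bis(triisopropylsilyloxy)phenoxy]-2-[2-methoxy-3-[(E)-3-methylbut-1-enyl]-4-(triisopropylsilyloxy)phenyl]propanoate (racemic)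
Conditions: Cs2CO3 (20 mol %), MeCN, rt
Reagents that add atoms: none
Why: Oxa-Michael addition, in which the phenoxide of 26 (its only free oxygen) adds to the β-carbon of the 2-arylacrylate and the ester enolate is protonated by the next phenol, so catalytic base suffices; the future C3 is formed racemic here and is set in step 15.

Step 12
Reactants: 27 the racemic methyl ester from step 11
Product: 28 3-[4-(3-methylbut-2-enyl)-3,5-bis(triisopropylsilyloxy)phenoxy]-2-[2-methoxy-3-[(E)-3-methylbut-1-enyl]-4-(triisopropylsilyloxy)phenyl]propanoic acid (racemic)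
Conditions: Me3SnOH (5 equiv), ClCH2CH2Cl, 70 °C; 5% aqueous HCl wash
Reagents that add atoms: trimethyltin hydroxide, C[Sn](C)(C)O
Why: Ester hydrolysis with Me3SnOH, chosen because its near-neutral conditions should avoid the E1cB loss of phenoxide (retro-oxa-Michael) that hydroxide could cause and should leave the aryl silyl ethers intact.

Step 13
Reactants: 28 the racemic acid from step 12
Product: 30 3-[2-methoxy-3-[(E)-3-methylbut-1-enyl]-4-(triisopropylsilyloxy)phenyl]-6-(3-methylbut-2-enyl)-5,7-bis(triisopropylsilyloxy)-2,3-dihydrochromen-4-one (racemic), via acyl trifluoroacetate 29 (not isolated)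
Conditions: (CF3CO)2O (1.5 equiv), CH2Cl2, −20 to 0 °C, short reaction time
Reagents that add atoms: trifluoroacetic anhydride, O=C(OC(=O)C(F)(F)F)C(F)(F)F (its atoms stay in 29 only)
Why: Intramolecular Friedel–Crafts acylation through mixed anhydride 29, in which the trioxygenated ring A is attacked at the position ortho to the ether oxygen (both such positions are equivalent), closing ring C at C4–C4a by electrophilic aromatic substitution and placing the prenyl group at C6 without a regiochemical choice; no Lewis acid is used and the exposure is short and cold so that the two side-chain alkenes and the silyl ethers are spared.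

Step 14
Reactants: 30 the racemic silyl-protected isoflavanone
Product: 32 3-[2-methoxy-3-[(E)-3-methylbut-1-enyl]-4-(triisopropylsilyloxy)phenyl]-6-(3-methylbut-2-enyl)-5,7-bis(triisopropylsilyloxy)-2H-chromen-4-yl prop-2-enyl carbonate, via sodium enolate 31 (not isolated)
Conditions: NaN(SiMe3)2 (1.1 equiv), THF, −78 °C; allyl chloroformate (1.3 equiv), −78 to −40 °C
Reagents that add atoms: allyl chloroformate, C=CCOC(=O)Cl; NaN(SiMe3)2, C[Si](C)(C)N([Na])[Si](C)(C)C (sodium stays in 31 only)
Why: O-Acylation of an enolate, in which the tetrasubstituted aryl-conjugated sodium enolate of 30 should react at oxygen with the chloroformate to give the allyl enol carbonate and so erase the C3 stereocentre; the low temperature suppresses ring opening by retro-oxa-Michael.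

Step 15
Reactants: 32 the allyl enol carbonate
Product: 33 (3S)-3-[2-methoxy-3-[(E)-3-methylbut-1-enyl]-4-(triisopropylsilyloxy)phenyl]-6-(3-methylbut-2-enyl)-5,7-bis(triisopropylsilyloxy)-2,3-dihydrochromen-4-one
Conditions: Pd2(dba)3 (5 mol %), t-BuPHOX (12.5 mol %, the antipode that furnishes 33), Meldrum's acid (2.5 equiv), 1,4-dioxane, 40 °C
Reagents that add atoms: none
Why: Palladium-catalysed decarboxylative asymmetric protonation, in which zerovalent palladium ionises the allyl carbonate, CO2 is lost, and the chiral phosphinooxazoline palladium enolate is protonated by Meldrum's acid on one face, which sets C3 under catalyst control (S for the matched ligand antipode, see the remark); the ortho-methoxy group of ring B provides the hindered α-aryl group that this reaction type needs with isoflavanones.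

Step 16
Reactants: 33 the (3S) silyl-protected isoflavanone
Product: 34 (3S)-5,7-dihydroxy-3-[4-hydroxy-2-methoxy-3-[(E)-3-methylbut-1-enyl]phenyl]-6-(3-methylbut-2-enyl)-2,3-dihydrochromen-4-one (CNP0289142.1)
Conditions: Bu4NF (3.5 equiv), AcOH (4 equiv), THF, 0 °C
Reagents that add atoms: none
Why: Fluoride-mediated desilylation buffered with acetic acid, which should cleave the three aryl silyl ethers while the medium stays non-basic, so that the enolisable C3 stereocentre next to the ketone is not racemised.

**Compound list**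

1 | methyl 4-chloro-4-oxobutanoate | COC(=O)CCC(=O)Cl | starting material
2 | tributyl(vinyl)stannane | C=C[Sn](CCCC)(CCCC)CCCC | starting material
3 | methyl 4-oxohex-5-enoate | COC(=O)CCC(=O)C=C | intermediate
4 | lithium 6-methoxy-6-oxohexa-1,3-dien-3-olate (lithium dienolate of 3) | COC(=O)CC=C(O[Li])C=C | intermediate
5 | methyl 4-oxo-3-(2,2,2-trifluoroacetyl)hex-5-enoate | COC(=O)CC(C(=O)C(F)(F)F)C(=O)C=C | intermediate
6 | methyl 3-diazo-4-oxohex-5-enoate | COC(=O)CC(=[N+]=[N-])C(=O)C=C | intermediate
7 | 3-methylbut-1-yne | CC(C)C#C | starting material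
8 | chlorobis(cyclopentadienyl)[(E)-3-methylbut-1-enyl]zirconium | CC(C)/C=C/[Zr](Cl)(C1C=CC=C1)C1C=CC=C1 | intermediate
9 | (E)-1-iodo-3-methylbut-1-ene | CC(C)/C=C/I | intermediate
10 | chloroacetaldehyde dimethyl acetal | COC(CCl)OC | starting material
11 | lithium methoxyacetylide | COC#C[Li] | intermediate
12 | chloro(methoxyethynyl)zinc | COC#C[Zn]Cl | intermediate
13 | (E)-1-methoxy-5-methylhex-3-en-1-yne | COC#C/C=C/C(C)C | intermediate
14 | methyl 3-(oxomethylidene)pent-4-enoate (vinylketene) | C=CC(=C=O)CC(=O)OC | intermediate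
15 | methyl 2-[1-ethenyl-2-methoxy-3-[(E)-3-methylbut-1-enyl]-4-oxocyclobut-2-en-1-yl]acetate (racemic) | COC(=O)CC1(C=C)C(OC)=C(/C=C/C(C)C)C1=O | intermediate
16 | methyl (3E)-3-ethenyl-4-methoxy-5-[(E)-3-methylbut-1-enyl]-6-oxohexa-3,5-dienoate (dienylketene) | COC(=O)C/C(C=C)=C(OC)/C(/C=C/C(C)C)=C=O | intermediate
17 | methyl 2-[6-methoxy-5-[(E)-3-methylbut-1-enyl]-4-oxocyclohexa-1,5-dien-1-yl]acetate | COC(=O)CC1=CCC(=O)C(/C=C/C(C)C)=C1OC | intermediate
18 | methyl 2-[4-hydroxy-2-methoxy-3-[(E)-3-methylbut-1-enyl]phenyl]acetate | COC(=O)Cc1ccc(O)c(/C=C/C(C)C)c1OC | intermediate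
19 | methyl 2-[2-methoxy-3-[(E)-3-methylbut-1-enyl]-4-(triisopropylsilyloxy)phenyl]acetate | COC(=O)Cc1ccc(O[Si](C(C)C)(C(C)C)C(C)C)c(/C=C/C(C)C)c1OC | intermediate
20 | methyl 3-hydroxy-2-[2-methoxy-3-[(E)-3-methylbut-1-enyl]-4-(triisopropylsilyloxy)phenyl]propanoate (racemic) | COC(=O)C(CO)c1ccc(O[Si](C(C)C)(C(C)C)C(C)C)c(/C=C/C(C)C)c1OC | intermediate
21 | methyl 2-[2-methoxy-3-[(E)-3-methylbut-1-enyl]-4-(triisopropylsilyloxy)phenyl]prop-2-enoate | COC(=O)C(=C)c1ccc(O[Si](C(C)C)(C(C)C)C(C)C)c(/C=C/C(C)C)c1OC | intermediate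
22 | phloroglucinol (benzene-1,3,5-triol) | Oc1cc(O)cc(O)c1 | starting material
23 | prenyl bromide (1-bromo-3-methylbut-2-ene) | CC(C)=CCBr | starting material
24 | 2-(3-methylbut-2-enyl)benzene-1,3,5-triol | CC(C)=CCc1c(O)cc(O)cc1O | intermediate
25 | 2-(3-methylbut-2-enyl)-1,3,5-tris(triisopropylsilyloxy)benzene | CC(C)=CCc1c(O[Si](C(C)C)(C(C)C)C(C)C)cc(O[Si](C(C)C)(C(C)C)C(C)C)cc1O[Si](C(C)C)(C(C)C)C(C)C | intermediate
26 | 4-(3-methylbut-2-enyl)-3,5-bis(triisopropylsilyloxy)phenol | CC(C)=CCc1c(O[Si](C(C)C)(C(C)C)C(C)C)cc(O)cc1O[Si](C(C)C)(C(C)C)C(C)C | intermediate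
27 | methyl 3-[4-(3-methylbut-2-enyl)-3,5-bis(triisopropylsilyloxy)phenoxy]-2-[2-methoxy-3-[(E)-3-methylbut-1-enyl]-4-(triisopropylsilyloxy)phenyl]propanoate (racemic) | COC(=O)C(COc1cc(O[Si](C(C)C)(C(C)C)C(C)C)c(CC=C(C)C)c(O[Si](C(C)C)(C(C)C)C(C)C)c1)c1ccc(O[Si](C(C)C)(C(C)C)C(C)C)c(/C=C/C(C)C)c1OC | intermediate
28 | 3-[4-(3-methylbut-2-enyl)-3,5-bis(triisopropylsilyloxy)phenoxy]-2-[2-methoxy-3-[(E)-3-methylbut-1-enyl]-4-(triisopropylsilyloxy)phenyl]propanoic acid (racemic) | OC(=O)C(COc1cc(O[Si](C(C)C)(C(C)C)C(C)C)c(CC=C(C)C)c(O[Si](C(C)C)(C(C)C)C(C)C)c1)c1ccc(O[Si](C(C)C)(C(C)C)C(C)C)c(/C=C/C(C)C)c1OC | intermediate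
29 | mixed anhydride of 28 and trifluoroacetic acid (racemic) | O=C(OC(=O)C(F)(F)F)C(COc1cc(O[Si](C(C)C)(C(C)C)C(C)C)c(CC=C(C)C)c(O[Si](C(C)C)(C(C)C)C(C)C)c1)c1ccc(O[Si](C(C)C)(C(C)C)C(C)C)c(/C=C/C(C)C)c1OC | intermediate
30 | 3-[2-methoxy-3-[(E)-3-methylbut-1-enyl]-4-(triisopropylsilyloxy)phenyl]-6-(3-methylbut-2-enyl)-5,7-bis(triisopropylsilyloxy)-2,3-dihydrochromen-4-one (racemic) | COc1c(C2COc3cc(O[Si](C(C)C)(C(C)C)C(C)C)c(CC=C(C)C)c(O[Si](C(C)C)(C(C)C)C(C)C)c3C2=O)ccc(O[Si](C(C)C)(C(C)C)C(C)C)c1/C=C/C(C)C | intermediate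
31 | sodium 3-[2-methoxy-3-[(E)-3-methylbut-1-enyl]-4-(triisopropylsilyloxy)phenyl]-6-(3-methylbut-2-enyl)-5,7-bis(triisopropylsilyloxy)-2H-chromen-4-olate | COc1c(C2=C(O[Na])c3c(O[Si](C(C)C)(C(C)C)C(C)C)c(CC=C(C)C)c(O[Si](C(C)C)(C(C)C)C(C)C)cc3OC2)ccc(O[Si](C(C)C)(C(C)C)C(C)C)c1/C=C/C(C)C | intermediate
32 | 3-[2-methoxy-3-[(E)-3-methylbut-1-enyl]-4-(triisopropylsilyloxy)phenyl]-6-(3-methylbut-2-enyl)-5,7-bis(triisopropylsilyloxy)-2H-chromen-4-yl prop-2-enyl carbonate | COc1c(C2=C(OC(=O)OCC=C)c3c(O[Si](C(C)C)(C(C)C)C(C)C)c(CC=C(C)C)c(O[Si](C(C)C)(C(C)C)C(C)C)cc3OC2)ccc(O[Si](C(C)C)(C(C)C)C(C)C)c1/C=C/C(C)C | intermediate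
33 | (3S)-3-[2-methoxy-3-[(E)-3-methylbut-1-enyl]-4-(triisopropylsilyloxy)phenyl]-6-(3-methylbut-2-enyl)-5,7-bis(triisopropylsilyloxy)-2,3-dihydrochromen-4-one | COc1c([C@H]2COc3cc(O[Si](C(C)C)(C(C)C)C(C)C)c(CC=C(C)C)c(O[Si](C(C)C)(C(C)C)C(C)C)c3C2=O)ccc(O[Si](C(C)C)(C(C)C)C(C)C)c1/C=C/C(C)C | intermediate
34 | (3S)-5,7-dihydroxy-3-[4-hydroxy-2-methoxy-3-[(E)-3-methylbut-1-enyl]phenyl]-6-(3-methylbut-2-enyl)-2,3-dihydrochromen-4-one | COc1c([C@H]2COc3cc(O)c(CC=C(C)C)c(O)c3C2=O)ccc(O)c1/C=C/C(C)C | target

**Step count and risks**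

Total step count: 16. Longest linear sequence: 11 steps (steps 1, 2, 5, 6, 7, 11, 12, 13, 14, 15, 16).

Steps most likely to fail:

Step 5 (key step). What may go wrong: a 1,2-hydride shift in the carbene in place of Wolff migration, photoisomerisation of the E alkene, or loss of the acryloyl diazo ketone by self-cycloaddition before it is photolysed. Fallback: thermal generation of the same vinylketene from a cyclobutenone, with no light and no carbene. It sets out from 1. Dehydrochlorination of 1 with Et3N in ethyl vinyl ether gives the ketene methyl 4-oxobut-3-enoate F1, which is trapped in a (2+2) cycloaddition as methyl 2-(2-ethoxy-4-oxocyclobutyl)acetate F2. Acid-catalysed elimination of ethanol gives methyl 2-(4-oxocyclobut-1-en-1-yl)acetate F3. Heating F3 with 13 in toluene at 80 °C opens the four-membered ring to 14, and the cascade then runs through 15, 16 and 17 and comes back to the route at 18.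

Step 2. What may go wrong: conjugate addition to, or polymerisation of, the unsubstituted vinyl ketone during enolate formation, and decomposition of the diazo enone on handling. Fallback: block the β-position with silicon. It sets out from 1. Stille acylation with commercial (E)-trimethyl[2-(tributylstannyl)ethenyl]silane gives methyl (E)-4-oxo-6-(trimethylsilyl)hex-5-enoate F4, a β-substituted enone of the kind for which this diazo transfer is routine. The same two-stage procedure, through methyl (E)-4-oxo-3-(2,2,2-trifluoroacetyl)-6-(trimethylsilyl)hex-5-enoate F5, gives methyl (E)-3-diazo-4-oxo-6-(trimethylsilyl)hex-5-enoate F6. Benzannulation of F6 with 13 as in step 5 should give methyl 2-[4-hydroxy-2-methoxy-3-[(E)-3-methylbut-1-enyl]-5-(trimethylsilyl)phenyl]acetate F7. Ipso-protodesilylation ortho to the phenol (Bu4NF, wet THF) comes back to the route at 18.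

Step 15. What may go wrong: poor facial selectivity in the protonation, since ring B carries only one ortho substituent and the 5-silyloxy group crowds the enolate. Fallback: dynamic kinetic resolution by asymmetric transfer hydrogenation. It sets out from 30. RuCl(p-cymene)[(S,S)-TsDPEN] with HCO2H/Et3N reduces the ketone while C3 epimerises, which should give the cis alcohol (3S,4S)-3-[2-methoxy-3-[(E)-3-methylbut-1-enyl]-4-(triisopropylsilyloxy)phenyl]-6-(3-methylbut-2-enyl)-5,7-bis(triisopropylsilyloxy)-3,4-dihydro-2H-chromen-4-ol F8. Oxidation with Dess–Martin periodinane buffered with NaHCO3 returns the ketone without touching C3 and comes back to the route at 33.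

**Further compounds**

F1 | step 5 | methyl 4-oxobut-3-enoate (ketene) | COC(=O)CC=C=O
F2 | step 5 | methyl 2-(2-ethoxy-4-oxocyclobutyl)acetate | COC(=O)CC1C(OCC)CC1=O
F3 | step 5 | methyl 2-(4-oxocyclobut-1-en-1-yl)acetate | COC(=O)CC1=CCC1=O
F4 | step 2 | methyl (E)-4-oxo-6-(trimethylsilyl)hex-5-enoate | COC(=O)CCC(=O)/C=C/[Si](C)(C)C
F5 | step 2 | methyl (E)-4-oxo-3-(2,2,2-trifluoroacetyl)-6-(trimethylsilyl)hex-5-enoate | COC(=O)CC(C(=O)C(F)(F)F)C(=O)/C=C/[Si](C)(C)C
F6 | step 2 | methyl (E)-3-diazo-4-oxo-6-(trimethylsilyl)hex-5-enoate | COC(=O)CC(=[N+]=[N-])C(=O)/C=C/[Si](C)(C)C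
F7 | step 2 | methyl 2-[4-hydroxy-2-methoxy-3-[(E)-3-methylbut-1-enyl]-5-(trimethylsilyl)phenyl]acetate | COC(=O)Cc1cc([Si](C)(C)C)c(O)c(/C=C/C(C)C)c1OC
F8 | step 15 | (3S,4S)-3-[2-methoxy-3-[(E)-3-methylbut-1-enyl]-4-(triisopropylsilyloxy)phenyl]-6-(3-methylbut-2-enyl)-5,7-bis(triisopropylsilyloxy)-3,4-dihydro-2H-chromen-4-ol | O[C@H]1[C@@H](c3ccc(O[Si](C(C)C)(C(C)C)C(C)C)c(/C=C/C(C)C)c3OC)COc2cc(O[Si](C(C)C)(C(C)C)C(C)C)c(CC=C(C)C)c(O[Si](C(C)C)(C(C)C)C(C)C)c21
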